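**Plan**
- With the butenolide numbered O1, C2 (lactone C=O), C3 (Me), C4 (CO2H), C5 (carbinol carbon), C5 is the only stereocentre. In the 5-hydroxybutenolide tautomer C5 is at the ketone level, and the tetrasubstituted C3=C4 bond holds C5 and the C2 carboxyl cis, so reduction at C5 can be followed directly by lactonisation.
- Retrosynthesis: remove the dioxolane from the chain ketone last; cut O1–C2 and C5–H back to the racemic lactol (open form: 4-oxo-enedioate); trace the lactol to a 2-alkyl-4-methylfuran-3-carboxylic acid (singlet oxygen).
- Cut the furan at C3–C4 and its O–C bond (Feist–Benary; chloroacetone supplies C2, C3 and the C3 methyl); cut C4–C5 (Meldrum's acid supplies C4 and its carboxyl); cut the terminal CH3–CO bond of the chain (MeMgBr on a Weinreb amide from cyclopentadecanolide).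
- Forward: chain (steps 1–4), furan ring (step 5), ketal and free acid (steps 6–7), furan to hydroxybutenolide (step 8), enzymatic reduction with closure of the γ-lactone (step 9), ketone release (step 10).
- Stereochemistry: (S) at C5 comes only from Re-face hydride delivery by an NADPH-dependent ketoreductase to the achiral open keto dicarboxylate; no later step touches C5.

Key step: step 9

Remark: the systematic names number the lactone ring from the other end (C5 of the discussion is C2 in the names); the ketoreductase is assumed to be the member of a screened enzyme panel that delivers hydride to the Re face of C5.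

**Step 1**
Reactants: 1 cyclopentadecanolide
Product: 2 15-hydroxy-N-methoxy-N-methylpentadecanamide
Conditions: MeNH(OMe)·HCl (1.5 equiv), iPrMgCl (3 equiv), THF, −20 → 0 °C; then 1 M HCl, 0 °C
Reagents that add atoms: N,O-dimethylhydroxylamine hydrochloride, Cl.CNOC
Why: Weinreb amide formation by aminolysis of the lactone with the chloromagnesium amide opens the unstrained macrolactone, and the sixteen-membered ring cannot re-close under the conditions.

**Step 2**
Reactants: 2 15-hydroxy-N-methoxy-N-methylpentadecanamide
Product: 3 16-hydroxyhexadecan-2-one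
Conditions: MeMgBr (3 equiv), THF, 0 °C; then 1 M HCl, 0 °C
Reagents that add atoms: methylmagnesium bromide, C[Mg]Br
Why: Weinreb ketone synthesis; after the hydroxyl is deprotonated, MeMgBr adds once to give a chelated tetrahedral intermediate that collapses to the methyl ketone only on acidic quench, so no tertiary alcohol should form.

**Step 3**
Reactants: 3 16-hydroxyhexadecan-2-one
Product: 4 15-oxohexadecanoic acid
Conditions: PhI(OAc)2 (2.2 equiv), TEMPO (cat.), MeCN/H2O (1:1), rt
Reagents that add atoms: water, O
Why: Oxoammonium (TEMPO) oxidation takes the primary alcohol through the aldehyde hydrate to the carboxylic acid and leaves the methyl ketone alone (no hypochlorite, hence no haloform cleavage).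

**Step 4**
Reactants: 4 15-oxohexadecanoic acid; 5 Meldrum's acid
Product: 7 ethyl 3,17-dioxooctadecanoate, via acyl Meldrum's acid 6 (not isolated)
Conditions: 5, DCC, DMAP, CH2Cl2, 0 °C → rt, filter; then EtOH, reflux
Reagents that add atoms: ethanol, CCO
Why: Carbodiimide C-acylation of Meldrum's acid followed by ethanolysis through the acylketene (loss of acetone and CO2) is the standard conversion of a carboxylic acid into its β-keto ester; the remote ketone is a spectator.

**Step 5**
Reactants: 7 ethyl 3,17-dioxooctadecanoate; 8 chloroacetone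
Product: 10 ethyl 4-methyl-2-(14-oxopentadecyl)furan-3-carboxylate, via hydroxydihydrofuran 9 (not isolated)
Conditions: 8 (1.5 equiv), pyridine, 60 °C; then TsOH·H2O (cat.), toluene, 80 °C
Reagents that add atoms: none
Why: Feist–Benary furan synthesis; under weak base the β-keto ester carbon adds aldol-wise to the ketone of chloroacetone, the enol oxygen displaces chloride, and acid-promoted loss of water from the tertiary carbinol aromatises the ring, which places the methyl at furan C4 and leaves C5 unsubstituted.

**Step 6**
Reactants: 10 ethyl 4-methyl-2-(14-oxopentadecyl)furan-3-carboxylate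
Product: 11 ethyl 4-methyl-2-[13-(2-methyl-1,3-dioxolan-2-yl)tridecyl]furan-3-carboxylate
Conditions: HOCH2CH2OH, TsOH·H2O (cat.), toluene, reflux, Dean–Stark trap
Reagents that add atoms: ethylene glycol, OCCO
Why: Acid-catalysed ketalisation with azeotropic removal of water masks the only ketone; the electron-poor 3-furoate tolerates TsOH and its doubly flanked ester exchanges only slowly.

**Step 7**
Reactants: 11 ethyl 4-methyl-2-[13-(2-methyl-1,3-dioxolan-2-yl)tridecyl]furan-3-carboxylate
Product: 12 4-methyl-2-[13-(2-methyl-1,3-dioxolan-2-yl)tridecyl]furan-3-carboxylic acid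
Conditions: KOH, EtOH/H2O, 70 °C; then 1 M HCl to pH 4, 0 °C
Reagents that add atoms: potassium hydroxide, [K+].[OH-]
Why: Saponification of the hindered conjugated ester needs heat, nothing else in the molecule is base-labile, and acidifying only to pH 4 in the cold keeps the dioxolane.

**Step 8**
Reactants: 12 4-methyl-2-[13-(2-methyl-1,3-dioxolan-2-yl)tridecyl]furan-3-carboxylic acid
Product: 14 racemic 2-hydroxy-4-methyl-2-[13-(2-methyl-1,3-dioxolan-2-yl)tridecyl]-5-oxo-2,5-dihydrofuran-3-carboxylic acid, via furan endoperoxide 13 (not isolated)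
Conditions: O2, tetraphenylporphyrin (cat.), iPr2NEt (2.5 equiv), visible light, CH2Cl2, −78 → 0 °C; citric acid wash
Reagents that add atoms: oxygen, O=O
Why: [4+2] cycloaddition of singlet oxygen across the furan α-carbons gives the endoperoxide, and Kornblum–DeLaMare deprotonation of its single ring C–H by the amine makes that carbon the lactone carbonyl and the chain-bearing carbon the lactol, so only one hydroxybutenolide can form.

**Step 9**
Reactants: 14 racemic 2-hydroxy-4-methyl-2-[13-(2-methyl-1,3-dioxolan-2-yl)tridecyl]-5-oxo-2,5-dihydrofuran-3-carboxylic acid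
Product: 17 (S)-4-methyl-2-[13-(2-methyl-1,3-dioxolan-2-yl)tridecyl]-5-oxo-2,5-dihydrofuran-3-carboxylic acid, via open keto dicarboxylate 15 (not isolated), via (S)-hydroxy dicarboxylate 16 (not isolated)
Conditions: ketoreductase ((S)-selective, NADPH-dependent), NADP+ (cat.), glucose dehydrogenase, D-glucose, KH2PO4/K2HPO4 buffer pH 7.5, DMSO (10% v/v), 30 °C; then citric acid to pH 3.5, EtOAc, 5 °C
Reagents that add atoms: none
Why: Proposed new method: at pH 7.5 the racemic lactol 14 ionises and opens to the single achiral (E)-acylmethylfumarate dianion 15, so both enantiomers of 14 feed one ketone; the ketoreductase passes the NADPH hydride to the Re face of the C5 carbonyl (new C5–H bond) and protonates the oxygen, while glucose dehydrogenase and glucose regenerate NADPH irreversibly. The closest known reactions are ketoreductase reductions of 4-oxo acids and esters whose hydroxy acids lactonise to γ-lactones, and the NaBH4 reduction of 5-hydroxybutenolides to racemic butenolides. On acidification the C5 hydroxyl of 16 adds to the cis C2 carboxyl in a 5-exo-trig lactonisation that forms O1–C2; closure on the C4 carboxyl would need a four-membered ring. The (S) configuration at C5 is set by the enzyme pocket alone, which must distinguish the long alkyl arm from the dianionic alkene. The step needs chemoselectivity for the C5 ketone and no loss of configuration: the dioxolane hides the chain ketone, the tetrasubstituted C3=C4 bond fixes the cis geometry for ring closure, and open 16 has no acidic C5–H.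

**Step 10**
Reactants: 17 (S)-4-methyl-2-[13-(2-methyl-1,3-dioxolan-2-yl)tridecyl]-5-oxo-2,5-dihydrofuran-3-carboxylic acid
Product: 18 (S)-4-methyl-5-oxo-2-(14-oxopentadecyl)-2,5-dihydrofuran-3-carboxylic acid
Conditions: 1 M HCl, THF, rt
Reagents that add atoms: water, O
Why: Acid-catalysed hydrolysis of the dioxolane releases the methyl ketone; the butenolide acid is stable to dilute acid and the C5–H is not enolised under these conditions, so the configuration should be kept.

**Compound list**
1 | cyclopentadecanolide (oxacyclohexadecan-2-one) | O=C1CCCCCCCCCCCCCCO1 | starting material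
2 | 15-hydroxy-N-methoxy-N-methylpentadecanamide | CON(C)C(=O)CCCCCCCCCCCCCCO | intermediate
3 | 16-hydroxyhexadecan-2-one | CC(=O)CCCCCCCCCCCCCCO | intermediate
4 | 15-oxohexadecanoic acid | CC(=O)CCCCCCCCCCCCCC(=O)O | intermediate
5 | Meldrum's acid (2,2-dimethyl-1,3-dioxane-4,6-dione) | CC1(C)OC(=O)CC(=O)O1 | starting material
6 | 5-(1-hydroxy-15-oxohexadecylidene)-2,2-dimethyl-1,3-dioxane-4,6-dione (acyl Meldrum's acid, not isolated) | CC(=O)CCCCCCCCCCCCCC(O)=C1C(=O)OC(C)(C)OC1=O | intermediate
7 | ethyl 3,17-dioxooctadecanoate | CC(=O)CCCCCCCCCCCCCC(=O)CC(=O)OCC | intermediate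
8 | chloroacetone (1-chloropropan-2-one) | CC(=O)CCl | starting material
9 | ethyl 4-hydroxy-4-methyl-2-(14-oxopentadecyl)-4,5-dihydrofuran-3-carboxylate (racemic, not isolated) | CC(=O)CCCCCCCCCCCCCC1=C(C(=O)OCC)C(C)(O)CO1 | intermediate
10 | ethyl 4-methyl-2-(14-oxopentadecyl)furan-3-carboxylate | CC(=O)CCCCCCCCCCCCCc1occ(C)c1C(=O)OCC | intermediate
11 | ethyl 4-methyl-2-[13-(2-methyl-1,3-dioxolan-2-yl)tridecyl]furan-3-carboxylate | CC1(OCCO1)CCCCCCCCCCCCCc2occ(C)c2C(=O)OCC | intermediate
12 | 4-methyl-2-[13-(2-methyl-1,3-dioxolan-2-yl)tridecyl]furan-3-carboxylic acid | CC1(OCCO1)CCCCCCCCCCCCCc2occ(C)c2C(=O)O | intermediate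
13 | 6-methyl-4-[13-(2-methyl-1,3-dioxolan-2-yl)tridecyl]-2,3,7-trioxabicyclo[2.2.1]hept-5-ene-5-carboxylic acid (racemic endoperoxide, not isolated) | CC1(OCCO1)CCCCCCCCCCCCCC23OOC(O2)C(C)=C3C(=O)O | intermediate
14 | 2-hydroxy-4-methyl-2-[13-(2-methyl-1,3-dioxolan-2-yl)tridecyl]-5-oxo-2,5-dihydrofuran-3-carboxylic acid (racemic lactol) | CC1(OCCO1)CCCCCCCCCCCCCC2(O)OC(=O)C(C)=C2C(=O)O | intermediate
15 | (E)-2-methyl-3-[14-(2-methyl-1,3-dioxolan-2-yl)tetradecanoyl]but-2-enedioic acid (present as the dianion, not isolated) | CC1(OCCO1)CCCCCCCCCCCCCC(=O)/C(C(=O)O)=C(/C)C(=O)O | intermediate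
16 | (E)-2-[(1S)-1-hydroxy-14-(2-methyl-1,3-dioxolan-2-yl)tetradecyl]-3-methylbut-2-enedioic acid (present as the dianion, not isolated) | CC1(OCCO1)CCCCCCCCCCCCC[C@H](O)/C(C(=O)O)=C(/C)C(=O)O | intermediate
17 | (S)-4-methyl-2-[13-(2-methyl-1,3-dioxolan-2-yl)tridecyl]-5-oxo-2,5-dihydrofuran-3-carboxylic acid | CC1(OCCO1)CCCCCCCCCCCCC[C@@H]2OC(=O)C(C)=C2C(=O)O | intermediate
18 | (S)-4-methyl-5-oxo-2-(14-oxopentadecyl)-2,5-dihydrofuran-3-carboxylic acid | CC(=O)CCCCCCCCCCCCC[C@@H]1OC(=O)C(C)=C1C(=O)O | target

**Step count and risks**
Total steps: 10. Longest linear sequence: 10 steps (1 to 18).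

Steps most likely to fail:

1. Step 9 (proposed new method). The enzyme may fail to bind or turn over the bulky, soap-like dianionic ketone, or hydride may be delivered to both faces of C5. Fallback with known chemistry, setting out from 14: reduction with NaBH4 in aqueous NaOH/THF at 0 °C and acidification to pH 3.5 should give the racemic butenolide acid F1. Its enantiomers would then be separated by preparative supercritical-fluid chromatography on a chiral stationary phase, and the (S)-enantiomer is 17, where the route resumes.

2. Step 8. The endoperoxide of the free furoic acid may break down by paths other than Kornblum–DeLaMare deprotonation (decarboxylation, Baeyer–Villiger-type acyl shift), or the amine may be consumed by photo-oxidation. Fallback from 12: oxidative ring opening with NBS and NaHCO3 in acetone/H2O at −20 °C should give the keto enal acid (E)-3-methyl-2-[14-(2-methyl-1,3-dioxolan-2-yl)tetradecanoyl]-4-oxobut-2-enoic acid F2. Pinnick oxidation of its aldehyde (NaClO2, NaH2PO4, 2-methyl-2-butene, tBuOH/H2O) then gives 15, which closes to lactol 14, where the route resumes.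

3. Step 5. The enolate may attack the CH2Cl carbon first (C-alkylation), which after Paal–Knorr-type closure leads to the 5-methyl regioisomer; pyridine may also be quaternised by chloroacetone, or dehydration may stall. Fallback from 7: oxidative [3+2] annulation with ethyl 1-propenyl ether mediated by (NH4)2Ce(NO3)6 and NaHCO3 in MeCN at 0 °C should give ethyl 5-ethoxy-4-methyl-2-(14-oxopentadecyl)-4,5-dihydrofuran-3-carboxylate F3. The regiochemistry is fixed because the dicarbonyl radical adds to the methyl-bearing alkene carbon. TsOH (cat.) in toluene at 80 °C then eliminates ethanol to give furan 10, where the route resumes.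

**Further compounds**
F1 | step 9 | racemic 4-methyl-2-[13-(2-methyl-1,3-dioxolan-2-yl)tridecyl]-5-oxo-2,5-dihydrofuran-3-carboxylic acid | CC1(OCCO1)CCCCCCCCCCCCCC2OC(=O)C(C)=C2C(=O)O
F2 | step 8 | (E)-3-methyl-2-[14-(2-methyl-1,3-dioxolan-2-yl)tetradecanoyl]-4-oxobut-2-enoic acid | CC1(OCCO1)CCCCCCCCCCCCCC(=O)/C(C(=O)O)=C(/C)C=O
F3 | step 5 | ethyl 5-ethoxy-4-methyl-2-(14-oxopentadecyl)-4,5-dihydrofuran-3-carboxylate (mixture of diastereomers) | CC(=O)CCCCCCCCCCCCCC1=C(C(=O)OCC)C(C)C(OCC)O1
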